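**Retrosynthetic overview**
1. Target 12 ⇐ oxanorbornadiene 11: benzoate opens the oxygen bridge anti (SN2′), forming the C5–OBz bond trans to the retained bridge oxygen (C6–OH) and leaving the 1,3-diene.
2. 11 ⇐ ester 7: reduction of the ester to CH2OH, then esterification with benzoic acid (made from benzaldehyde).
3. 7 ⇐ meso dibromo ketone 4 (key step): Favorskii-type (semibenzilic) 1,2-shift contracts the seven-membered carbocycle to the six-membered one; the carbonyl carbon becomes the exocyclic carbon and the desymmetrisation sets the absolute configuration.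
4. 4 ⇐ furan + 1,1,3,3-tetrabromoacetone by oxyallyl [4+3] cycloaddition.
5. Ring order: oxygen-bridged seven-membered carbocycle, then contraction to the oxygen-bridged six-membered carbocycle, then opening of the bridge.

Assumption: the target is numbered C1 (carries CH2OBz), C5 (benzoate), C6 (free OH); the given SMILES is the trans (5R,6R) isomer.

**Route**

Step 1
Reactants: 1 furan; 2 1,1,3,3-tetrabromoacetone
Product: 4 meso-(1R,2S,4R,5S)-2,4-dibromo-8-oxabicyclo[3.2.1]oct-6-en-3-one, via zinc oxyallyl cation 3 (not isolated)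
Conditions: Zn–Ag couple (1.2 equiv Zn), furan (5 equiv), THF, −10 °C → rt; cis isomer crystallised
Reagents that add atoms: none
Why: Zinc reduces the tetrabromide to the 1,3-dibromo-2-oxyallyl cation, which adds across furan in a [4+3] cycloaddition (Noyori/Hoffmann type); the compact transition state gives the cis dibromide with both bromines equatorial, a meso compound, so no absolute configuration is set here.

Step 2
Reactants: 4
Product: 7 methyl (1S,4R)-7-oxabicyclo[2.2.1]hepta-2,5-diene-2-carboxylate, via hemiketal oxyanion 5 (not isolated), via bromo ester 6 (not isolated)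
Conditions: MeOH (3 equiv), Cs2CO3 (2.5 equiv), N-(9-anthracenylmethyl)cinchonidinium or -cinchoninium chloride (10 mol %; pseudo-enantiomer chosen for (1S,4R)-7), toluene, −30 → 0 °C
Reagents that add atoms: methanol (CO)
Why: Proposed new method: enantioselective semibenzilic (quasi-Favorskii) ring contraction of a meso α,α′-dibromo ketone under chiral phase-transfer catalysis; methoxide adds to the ketone, the cinchona-ammonium cation pairs with the oxyanion and its 9-OH hydrogen-bonds to one of the two enantiotopic equatorial bromides, so the C3–C2 bond antiperiplanar to the C4–Br bond shifts to C4 with inversion (1,2-shift, seven- to six-membered carbocycle, former carbonyl carbon now the exocyclic ester carbon), and E1cB loss of the second HBr gives the diene; displacing the bromide on the R-configured C4 puts the ester next to the former C5 bridgehead and gives (1S,4R); closest known reactions are the racemic Favorskii and quasi-Favorskii contractions of α-halo [4+3] cycloadducts and cinchona-ammonium phase-transfer desymmetrisations.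

Step 3
Reactants: 7
Product: 8 [(1S,4R)-7-oxabicyclo[2.2.1]hepta-2,5-dien-2-yl]methanol
Conditions: i-Bu2AlH (2.2 equiv), CH2Cl2, −78 °C; aq. potassium sodium tartrate
Reagents that add atoms: none
Why: 1,2-reduction of the conjugated ester by the aluminium hydride at low temperature gives the allylic alcohol; the bridgehead stereocentres are not touched.

Step 4
Reactants: 9 benzaldehyde
Product: 10 benzoic acid
Conditions: KHSO5 (as 2KHSO5·KHSO4·K2SO4, 1.1 equiv KHSO5), DMF, rt
Reagents that add atoms: potassium peroxymonosulfate ([K+].[O-]S(=O)(=O)OO)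
Why: Peroxymonosulfate oxidation of an aryl aldehyde to the carboxylic acid (hydride shift in the peroxy adduct, Baeyer–Villiger type); no stereocentre is involved.

Step 5
Reactants: 8; 10 benzoic acid
Product: 11 [(1S,4R)-7-oxabicyclo[2.2.1]hepta-2,5-dien-2-yl]methyl benzoate
Conditions: DCC (1.1 equiv), DMAP (10 mol %), CH2Cl2, 0 °C → rt
Reagents that add atoms: none
Why: Steglich esterification of the primary allylic alcohol under neutral, mild conditions that the acid-sensitive oxanorbornadiene tolerates; stereocentres untouched.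

Step 6
Reactants: 11; 10 benzoic acid
Product: 12 [(5R,6R)-5-(benzoyloxy)-6-hydroxycyclohexa-1,3-dien-1-yl]methyl benzoate
Conditions: [Rh(cod)Cl]2 (2.5 mol %), (R)-1-[(S)-2-(diphenylphosphino)ferrocenyl]ethyl-di-tert-butylphosphine (6 mol %, the ligand enantiomer matched to 11, to be confirmed on a test scale), 10 (1.5 equiv), Et3N (1.5 equiv), THF, 40 °C
Reagents that add atoms: none
Why: Rhodium-catalysed anti-SN2′ ring opening of an oxabicyclic alkene with a carboxylate (Lautens type), here on an enantiopure substrate: monovalent rhodium binds the unsubstituted C5=C6 alkene on the oxygen face and inserts into the C4–O bond remote from the substituted carbon, and benzoate attacks C6 from the face opposite to the metal, so the new C–O bond (target C5, R) is trans to the retained C1–O bond (target C6, R) and the 1,3-diene is formed.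

**Compound list**
1 | furan | c1ccoc1 | starting material
2 | 1,1,3,3-tetrabromoacetone | BrC(Br)C(=O)C(Br)Br | starting material
3 | 1,3-dibromo-2-[(bromozincio)oxy]allyl cation bromide | Br/C=C(\O[Zn]Br)[CH+]Br.[Br-] | intermediate
4 | meso-(1R,2S,4R,5S)-2,4-dibromo-8-oxabicyclo[3.2.1]oct-6-en-3-one | O=C1[C@@H](Br)[C@H]2C=C[C@H](O2)[C@H]1Br | intermediate
5 | cesium (1R,2S,3r,4R,5S)-2,4-dibromo-3-methoxy-8-oxabicyclo[3.2.1]oct-6-en-3-olate | CO[C@]1([O-])[C@@H](Br)[C@H]2C=C[C@H](O2)[C@H]1Br.[Cs+] | intermediate
6 | methyl (1S,2S,3R,4R)-3-bromo-7-oxabicyclo[2.2.1]hept-5-ene-2-carboxylate | COC(=O)[C@H]1[C@@H](Br)[C@H]2C=C[C@@H]1O2 | intermediate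
7 | methyl (1S,4R)-7-oxabicyclo[2.2.1]hepta-2,5-diene-2-carboxylate | COC(=O)C1=C[C@H]2C=C[C@@H]1O2 | intermediate
8 | [(1S,4R)-7-oxabicyclo[2.2.1]hepta-2,5-dien-2-yl]methanol | OCC1=C[C@H]2C=C[C@@H]1O2 | intermediate
9 | benzaldehyde | O=Cc1ccccc1 | starting material
10 | benzoic acid | OC(=O)c1ccccc1 | intermediate
11 | [(1S,4R)-7-oxabicyclo[2.2.1]hepta-2,5-dien-2-yl]methyl benzoate | O=C(OCC1=C[C@H]2C=C[C@@H]1O2)c1ccccc1 | intermediate
12 | [(5R,6R)-5-(benzoyloxy)-6-hydroxycyclohexa-1,3-dien-1-yl]methyl benzoate | O=C(OCC1=CC=C[C@@H](OC(=O)c2ccccc2)[C@@H]1O)c1ccccc1 | target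

**Totals**
Total steps: 6. Longest linear sequence: 5 (steps 1, 2, 3, 5, 6; step 4 is a one-step side branch).

**Three steps most likely to fail**

Step 2 (the proposed new step). The selectivity between the two enantiotopic bromides is untested, an uncatalysed racemic background reaction is possible, and methoxide can add to the strained enoate 7. Fallback with known chemistry, setting out from 4: the classical Favorskii contraction with achiral NaOMe in MeOH at 0 °C passes through the racemic bromo ester rac-methyl (1S,2S,3R,4R)-3-bromo-7-oxabicyclo[2.2.1]hept-5-ene-2-carboxylate F3 (not isolated) and gives racemic methyl 7-oxabicyclo[2.2.1]hepta-2,5-diene-2-carboxylate F4. The enantiomers of F4 are separated by preparative chromatography on a chiral stationary phase, and the (1S,4R) enantiomer comes back to the route as 7.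

Step 6. Carboxylate openings of this kind are established for benzo-fused oxabicycles, whereas 11 is a non-benzo, unsymmetrical diene. Insertion into the other C–O bond would give the regioisomer, and the product can undergo acyl migration or aromatise. Fallback, setting out from 11 and changing to an alcohol nucleophile with a protecting-group relay: the same rhodium catalysis with 4-methoxybenzyl alcohol (the best-documented nucleophile class) gives the ether [(5R,6R)-6-hydroxy-5-[(4-methoxyphenyl)methoxy]cyclohexa-1,3-dien-1-yl]methyl benzoate F5. Silylation (Et3SiOTf, 2,6-lutidine) gives [(5R,6R)-5-[(4-methoxyphenyl)methoxy]-6-(triethylsilyloxy)cyclohexa-1,3-dien-1-yl]methyl benzoate F6. DDQ in buffered CH2Cl2/H2O frees the C5 alcohol [(5R,6R)-5-hydroxy-6-(triethylsilyloxy)cyclohexa-1,3-dien-1-yl]methyl benzoate F7. Esterification with 10 (DCC, DMAP) gives [(5R,6R)-5-(benzoyloxy)-6-(triethylsilyloxy)cyclohexa-1,3-dien-1-yl]methyl benzoate F8, and HF·pyridine removes the silyl group to come back to the route at 12.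

Step 1. The zinc-mediated cycloaddition can give cis/trans mixtures, over-reduction and a modest yield, and only the meso cis isomer is useful. Fallback, setting out from 1 and generating the oxyallyl cation by base instead of by reduction (Föhlisch-type conditions): furan 1 and 1,1,3-trichloroacetone with CF3CH2ONa in CF3CH2OH give, under equilibrating conditions, meso-(1R,2S,4R,5S)-2,4-dichloro-8-oxabicyclo[3.2.1]oct-6-en-3-one F1. F1 takes the place of 4 under the step 2 conditions, passes through methyl (1S,2S,3R,4R)-3-chloro-7-oxabicyclo[2.2.1]hept-5-ene-2-carboxylate F2 (not isolated), and comes back to the route at 7.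

**Further compounds**
F1 | step 1 | meso-(1R,2S,4R,5S)-2,4-dichloro-8-oxabicyclo[3.2.1]oct-6-en-3-one | O=C1[C@@H](Cl)[C@H]2C=C[C@H](O2)[C@H]1Cl
F2 | step 1 | methyl (1S,2S,3R,4R)-3-chloro-7-oxabicyclo[2.2.1]hept-5-ene-2-carboxylate | COC(=O)[C@H]1[C@@H](Cl)[C@H]2C=C[C@@H]1O2
F3 | step 2 | rac-methyl (1S,2S,3R,4R)-3-bromo-7-oxabicyclo[2.2.1]hept-5-ene-2-carboxylate | COC(=O)[C@H]1[C@@H](Br)[C@H]2C=C[C@@H]1O2
F4 | step 2 | racemic methyl 7-oxabicyclo[2.2.1]hepta-2,5-diene-2-carboxylate | COC(=O)C1=CC2C=CC1O2
F5 | step 6 | [(5R,6R)-6-hydroxy-5-[(4-methoxyphenyl)methoxy]cyclohexa-1,3-dien-1-yl]methyl benzoate | O=C(OCC1=CC=C[C@@H](OCc2ccc(OC)cc2)[C@@H]1O)c1ccccc1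
F6 | step 6 | [(5R,6R)-5-[(4-methoxyphenyl)methoxy]-6-(triethylsilyloxy)cyclohexa-1,3-dien-1-yl]methyl benzoate | O=C(OCC1=CC=C[C@@H](OCc2ccc(OC)cc2)[C@@H]1O[Si](CC)(CC)CC)c1ccccc1
F7 | step 6 | [(5R,6R)-5-hydroxy-6-(triethylsilyloxy)cyclohexa-1,3-dien-1-yl]methyl benzoate | O=C(OCC1=CC=C[C@@H](O)[C@@H]1O[Si](CC)(CC)CC)c1ccccc1
F8 | step 6 | [(5R,6R)-5-(benzoyloxy)-6-(triethylsilyloxy)cyclohexa-1,3-dien-1-yl]methyl benzoate | O=C(OCC1=CC=C[C@@H](OC(=O)c2ccccc2)[C@@H]1O[Si](CC)(CC)CC)c1ccccc1
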